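# Proposed synthesis of CNP0212193.2 (methyl 6α-acetoxy-cis-communate) via hydroxyl-directed cyclopropanation

## Analysis of the target

- Target 29 is methyl (12Z)-6α-acetoxylabda-8(17),12,14-trien-19-oate, (4S,5R,6S,9S,10R); labdane numbering is used throughout. It is a trans-decalin (rings A and B) with a quaternary C4 (4α-CH3, axial 4β-CO2Me = C19), a quaternary C10 (axial β-CH3 = C20), 5α-H, an equatorial 6α-acetate, an exocyclic C8=C17 methylene, and an equatorial 9β side chain ending in a Z-configured C12=C13–C14=C15 diene.
- C19, C20 and the C9 chain all lie on the β-face; H5 and the C6 oxygen lie on the α-face. C5 is flanked by the two quaternary carbons C4 and C10, whose axial substituents are 1,3-diaxial.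
- Sensitive groups: the Z-diene (acid, heat, light), the exocyclic methylene (migrates into ring B under acid, or under base once C6 is a carbonyl), the acetate (base, hydride) and the hindered ester.
- Two latent reactivities shape the route. A 6β-oxygen sits cis and close to C19 and can close the 19,6β-lactone. A 6-oxo-Δ5(10),8(17) ring B is the non-aromatic tautomer of a phenol.
- The hard points are the C10 quaternary methyl next to C9 and two bonds from C4, the equatorial 6α-oxygen (which hydride reagents do not deliver between two β-axial groups), and the Z trisubstituted diene.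
- The strategy rests on one feature: C20 on C10 is 1,3 and cis to a β-oxygen on C6 across C5. A 6β-hydroxyl on a C5=C10 alkene can therefore hand a CH2 group to the β-face of C10; the extra C5–C20 bond is cut later through the C6 ketone, which is then reduced to the 6α-alcohol.

## Retrosynthetic reasoning

**Diene (C13–C14, then C12=C13).** 29 is cut at C13–C14 to the Z vinyl iodide 28 and a vinyl tin reagent. The Z geometry is stored in 28 and the coupling retains it, so the diene appears only in the last step. 28 is cut at C12=C13 to aldehyde 27; the forward olefination must give the iodide cis to C11.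

**Functional-group adjustments.** 27 comes from alcohol 26, that from silyl ether 25, and the acetate of 25 from the 6α-alcohol 24. Acetylation before desilylation avoids any hydride or base after the acetate is in place.

**C6 configuration.** 24 is traced to ketone 23. The β-face of C6 is blocked by C20 and the C19 ester, so hydride would give the 6β-alcohol. The forward step must be an electron-transfer reduction that places the C–O bond equatorial.

**C5–C20 bond.** 23 is traced to cyclopropyl ketone 22, in which C20 bridges C5 and C10. Reductive cleavage breaks the bond that overlaps with the carbonyl and leaves C20 as the C10 methyl and a C5 enolate. 22 is the oxidation product of carbinol 21.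

**Key disconnection (C10–C20 and C5–C20).** 21 is cut to the Δ5(10)-octalin 6β-ol 20 and a one-carbon zinc carbenoid. The C6 oxygen delivers CH2 to the β-face of the tetrasubstituted alkene and so sets the quaternary C10 that no intermolecular methyl addition would reach.

**C6 stereocentre and ring B (C6–C7).** 20 is the reagent-controlled reduction product of enone 19. 19 is not made by a carbonylative closure: an acylpalladium on C5 would add 5-exo to the 1,4-diene and give a five-membered ketone, and hot basic conditions would aromatise 19. Ring B is instead closed at C6–C7 from enal 17 by a carbonyl-ene reaction, which builds the C8 methylene and the C6 carbinol 18 without base. Mild oxidation then gives 19 for immediate reduction.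

**C5–C6 bond.** 17 comes from allylic alcohol 16, made from enol triflate 15 by coupling with a hydroxymethyl tin reagent. No acylpalladium is involved, so the isopropenyl group is not engaged. 15 is the enol triflate of ketone 14; C4 is quaternary, so only C10 can enolise.

**C17.** The isopropenyl group of 14 is traced through methyl ketone 13 to the vinyl group of 12. An allyl unit carrying a 2-methyl group cannot be introduced with catalyst control, so C17 is added after the stereocentre is set.

**C9–C10 bond and C9 stereocentre.** 12 is cut to enol silane 11 and allylic carbonate 5. A Claisen rearrangement on ring A would leave C9 uncontrolled relative to the remote C4. The iridium-catalysed branched allylation sets C9 by the ligand alone. 11 is the enol silane of keto ester 10.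

**C4 stereocentre.** 10 is cut at C4–CH3 to enamino ester 8, made from keto ester 6 and amino ester 7; the auxiliary fixes the quaternary centre at the outset.

**Carbonate.** 5 comes from E allylic alcohol 4, that from propargylic alcohol 3, and 3 from alkyne 1 and formaldehyde.

## Alternatives that were turned down

**Alternative 1:** Ring A would be closed last, at C4–C5.
- Forward key step: oxidation of the bis(enol silane) A2 (silyl ketene acetal on the C10 chain, silyl enol ether in ring B) with (NH4)2Ce(NO3)6 or at an anode, giving the 6-oxo trans-decalin A1.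
- For it: the C10 methyl is present from the start, the hindered C4–C5 bond and the C6 ketone arrive together, and the path to the decalin core is shorter than the chosen one. On these points it is stronger.
- Against it: the configuration of the new quaternary C4 depends on an acyclic ketene acetal approaching a ring radical cation, with no element that separates CH3 from CO2Me. A1 also lacks the C9 chain and C17. Both would have to be added beside a 6-oxo/8-oxo ring B, where C7, not C9, is the acidic position.
- Comparison: the chosen strategy fixes C4 at the keto ester stage and has the C9 chain and the C8 methylene in place before the bicycle is complete.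

**Alternative 2:** Both rings would be formed in one step by cutting C4–C5 and C9–C10.
- Forward key step: Mn(OAc)3 oxidises the β-keto ester of polyene A4 to the C4 radical; two 6-endo closures follow, and Cu(OAc)2 oxidises the C8 radical to the alkene, giving A3.
- For it: two rings, four stereocentres, the axial ester and the C8 methylene in a single operation, with the 6α-oxygen already in place. In step economy it is clearly ahead.
- Against it: all new stereocentres are relayed from the single allylic C6 silyloxy centre through a radical cascade. The oxidative termination can place the alkene in or out of ring B. A3 also carries a C3 ketone that must be removed in the presence of the ester, the methylene and the C6 oxygen.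
- Comparison: the chosen strategy is longer but gives each stereocentre its own control element and needs no deoxygenation.

**Alternative 3:** Ring B would be closed at C8–C9.
- Forward key step: Bu3SnH and AIBN generate the C8 vinyl radical from the 2-bromoallyl unit of A6, which adds 6-exo to the enoate on C10 to give A5.
- For it: the methylene arises directly, the 6α-oxygen needs no inversion, and the C9 chain ends in a useful ester; A5 is closer to the target than any intermediate of the chosen route before 24.
- Against it: A6 already contains C4, C5 and the quaternary C10 on one cyclohexane, so the angular methyl problem is moved into the substrate and not solved. C9 is set only by the conformational preference of the radical closure.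
- Comparison: the chosen strategy spends its key step on exactly that C10 centre.

Key step: step 16

Assumption: the enantiomer of each chiral controller (amino ester 7 in step 5, the phosphoramidite in step 7, the oxazaborolidine in step 15) is written as the usual models predict for the configuration drawn; if the sense proved opposite, the mirror-image reagent would be used.

## Route

Step 1
Reactants: 1 tert-butyl(but-3-yn-1-yloxy)dimethylsilane
Product: 3 5-[(tert-butyldimethylsilyl)oxy]pent-2-yn-1-ol, via lithium acetylide 2 (not isolated)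
Conditions: n-BuLi, THF, −78 °C; (CH2O)n, −78 °C → rt
Reagents that add atoms: formaldehyde (as paraformaldehyde), C=O
Why: Deprotonation of the terminal alkyne and addition of the acetylide to formaldehyde (alkynylation of an aldehyde) should give the propargylic alcohol; the silyl ether is inert to the base.

Step 2
Reactants: 3 5-[(tert-butyldimethylsilyl)oxy]pent-2-yn-1-ol
Product: 4 (2E)-5-[(tert-butyldimethylsilyl)oxy]pent-2-en-1-ol
Conditions: NaAlH2(OCH2CH2OMe)2, THF, 0 °C → rt; aq. NaK tartrate
Reagents that add atoms: none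
Why: Hydroxyl-directed trans-hydroalumination of the propargylic alcohol followed by protonolysis should give the E alkene only, which the allylation in step 7 requires.

Step 3
Reactants: 4 (2E)-5-[(tert-butyldimethylsilyl)oxy]pent-2-en-1-ol
Product: 5 (2E)-5-[(tert-butyldimethylsilyl)oxy]pent-2-en-1-yl methyl carbonate
Conditions: ClCO2Me, pyridine, CH2Cl2, 0 °C
Reagents that add atoms: methyl chloroformate, COC(=O)Cl
Why: O-Acylation of the primary allylic alcohol gives the carbonate leaving group for the allylation.

Step 4
Reactants: 6 methyl 2-oxocyclohexane-1-carboxylate; 7 D-valine tert-butyl ester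
Product: 8 methyl 2-{[(2R)-1-tert-butoxy-3-methyl-1-oxobutan-2-yl]amino}cyclohex-1-ene-1-carboxylate
Conditions: cat. TsOH, toluene, reflux, Dean–Stark
Reagents that add atoms: none
Why: Condensation of the amine with the β-keto ester gives the hydrogen-bonded enamino ester (vinylogous carbamate).

Step 5
Reactants: 8 methyl 2-{[(2R)-1-tert-butoxy-3-methyl-1-oxobutan-2-yl]amino}cyclohex-1-ene-1-carboxylate
Product: 10 methyl (1S)-1-methyl-2-oxocyclohexane-1-carboxylate, via C-methylated imine 9 (not isolated)
Conditions: LiN(i-Pr)2, toluene, HMPA (1 equiv), −78 °C; MeI, −78 → −40 °C; then aq. citric acid, rt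
Reagents that add atoms: iodomethane, CI; water, O
Why: Auxiliary-controlled alkylation of a lithiated enamine: lithium is chelated by the tert-butyl ester carbonyl, and in toluene–HMPA MeI attacks C4 from its Re face, setting the quaternary centre; hydrolysis of the imine releases the keto ester and returns 7.

Step 6
Reactants: 10 methyl (1S)-1-methyl-2-oxocyclohexane-1-carboxylate
Product: 11 methyl (1S)-1-methyl-2-[(trimethylsilyl)oxy]cyclohex-2-ene-1-carboxylate
Conditions: Me3SiOTf, Et3N, CH2Cl2, 0 °C
Reagents that add atoms: trimethylsilyl triflate, C[Si](C)(C)OS(=O)(=O)C(F)(F)F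
Why: Soft enolisation and O-silylation; C4 is quaternary, so only the C5=C10 enol silane can form.

Step 7
Reactants: 11 methyl (1S)-1-methyl-2-[(trimethylsilyl)oxy]cyclohex-2-ene-1-carboxylate; 5 (2E)-5-[(tert-butyldimethylsilyl)oxy]pent-2-en-1-yl methyl carbonate
Product: 12 methyl (1S)-3-{(3S)-5-[(tert-butyldimethylsilyl)oxy]pent-1-en-3-yl}-1-methyl-2-oxocyclohexane-1-carboxylate (C10 epimers)
Conditions: [Ir(cod)Cl]2 (2 mol%), (R,R,Ra)-binaphthol N,N-bis(1-phenylethyl)phosphoramidite (4 mol%, activated with n-PrNH2), CsF, ZnF2, DME, 50 °C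
Reagents that add atoms: none
Why: Iridium-catalysed allylic alkylation of a ketone enolate: the carbonate ionises to an allyliridium complex, and the fluoride-activated enolate attacks its substituted terminus, forming C9–C10 with branched regiochemistry. C9 is set by the ligand, independently of C4; the C10 mixture is erased in step 10.

Step 8
Reactants: 12 methyl (1S)-3-{(3S)-5-[(tert-butyldimethylsilyl)oxy]pent-1-en-3-yl}-1-methyl-2-oxocyclohexane-1-carboxylate
Product: 13 methyl (1S)-3-{(3R)-5-[(tert-butyldimethylsilyl)oxy]-2-oxopentan-3-yl}-1-methyl-2-oxocyclohexane-1-carboxylate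
Conditions: PdCl2 (10 mol%), CuCl, O2 (1 atm), DMF–H2O 7:1, rt
Reagents that add atoms: water, O
Why: Tsuji–Wacker oxidation of the vinyl group of a γ,δ-unsaturated ketone gives the methyl ketone by Markovnikov hydroxypalladation; the near-neutral medium should leave C9, now α to a ketone, configurationally intact.

Step 9
Reactants: 13 methyl (1S)-3-{(3R)-5-[(tert-butyldimethylsilyl)oxy]-2-oxopentan-3-yl}-1-methyl-2-oxocyclohexane-1-carboxylate
Product: 14 methyl (1S)-3-{(3R)-5-[(tert-butyldimethylsilyl)oxy]-2-methylpent-1-en-3-yl}-1-methyl-2-oxocyclohexane-1-carboxylate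
Conditions: Zn, CH2Br2, TiCl4, THF–CH2Cl2, 0 °C → rt
Reagents that add atoms: dibromomethane, BrCBr
Why: Takai–Lombardo methylenation with the non-basic zinc–titanium reagent turns the methyl ketone into the isopropenyl group (C8, C7, C17) without enolising C9; the ring ketone, between a quaternary and a tertiary carbon, should not react.

Step 10
Reactants: 14 methyl (1S)-3-{(3R)-5-[(tert-butyldimethylsilyl)oxy]-2-methylpent-1-en-3-yl}-1-methyl-2-oxocyclohexane-1-carboxylate
Product: 15 methyl (1S)-3-{(3S)-5-[(tert-butyldimethylsilyl)oxy]-2-methylpent-1-en-3-yl}-1-methyl-2-{[(trifluoromethyl)sulfonyl]oxy}cyclohex-2-ene-1-carboxylate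
Conditions: KN(SiMe3)2, THF, −78 °C; PhNTf2, −78 → 0 °C
Reagents that add atoms: N-phenylbis(trifluoromethanesulfonimide), O=S(=O)(N(c1ccccc1)S(=O)(=O)C(F)(F)F)C(F)(F)F
Why: The only α-hydrogen is on C10, so enolate O-sulfonylation gives the tetrasubstituted C5=C10 enol triflate and both C10 epimers converge.

Step 11
Reactants: 15 methyl (1S)-3-{(3S)-5-[(tert-butyldimethylsilyl)oxy]-2-methylpent-1-en-3-yl}-1-methyl-2-{[(trifluoromethyl)sulfonyl]oxy}cyclohex-2-ene-1-carboxylate
Product: 16 methyl (1S)-2-(hydroxymethyl)-1-methyl-3-{(3S)-5-[(tert-butyldimethylsilyl)oxy]-2-methylpent-1-en-3-yl}cyclohex-2-ene-1-carboxylate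
Conditions: Bu3SnCH2OH, Pd(PPh3)4 (10 mol%), LiCl, 1,4-dioxane, 90 °C
Reagents that add atoms: (tributylstannyl)methanol, CCCC[Sn](CCCC)(CCCC)CO
Why: Migita–Kosugi–Stille coupling transfers the hydroxymethyl group (C6) to C5 with retention of the alkene; no acylpalladium species is formed, so the isopropenyl group cannot insert. The γ-hydroxy ester is oxidised without storage to forestall lactonisation onto C19.

Step 12
Reactants: 16 methyl (1S)-2-(hydroxymethyl)-1-methyl-3-{(3S)-5-[(tert-butyldimethylsilyl)oxy]-2-methylpent-1-en-3-yl}cyclohex-2-ene-1-carboxylate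
Product: 17 methyl (1S)-2-formyl-1-methyl-3-{(3S)-5-[(tert-butyldimethylsilyl)oxy]-2-methylpent-1-en-3-yl}cyclohex-2-ene-1-carboxylate
Conditions: MnO2, CH2Cl2, rt
Reagents that add atoms: none
Why: Neutral, selective oxidation of the primary allylic alcohol gives the enal.

Step 13
Reactants: 17 methyl (1S)-2-formyl-1-methyl-3-{(3S)-5-[(tert-butyldimethylsilyl)oxy]-2-methylpent-1-en-3-yl}cyclohex-2-ene-1-carboxylate
Product: 18 methyl 6ξ-hydroxy-12-[(tert-butyldimethylsilyl)oxy]-13,14,15,16,20-pentanorlabda-5(10),8(17)-dien-19-oate (C6 epimers)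
Conditions: Me2AlCl (2.5 equiv), CH2Cl2, −78 → −40 °C; aq. NaK tartrate
Reagents that add atoms: none
Why: Lewis acid-promoted intramolecular carbonyl-ene reaction of type 2: the activated aldehyde carbon bonds to the terminal CH2 of the isopropenyl group (C6–C7) while a methyl hydrogen passes to oxygen, closing ring B as a 3-methylenecyclohexanol without base. C6 forms as a mixture, 6α expected to dominate (oxygen and C9 chain both pseudoaxial), and is levelled in step 14.

Step 14
Reactants: 18 methyl 6ξ-hydroxy-12-[(tert-butyldimethylsilyl)oxy]-13,14,15,16,20-pentanorlabda-5(10),8(17)-dien-19-oate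
Product: 19 methyl 6-oxo-12-[(tert-butyldimethylsilyl)oxy]-13,14,15,16,20-pentanorlabda-5(10),8(17)-dien-19-oate
Conditions: Dess–Martin periodinane, pyridine, CH2Cl2, 0 °C
Reagents that add atoms: none
Why: Dess–Martin oxidation under buffered conditions gives the enone; because 19 is an exocyclic-methylene tautomer of a phenol it is not heated, not exposed to acid or base, and is reduced at once.

Step 15
Reactants: 19 methyl 6-oxo-12-[(tert-butyldimethylsilyl)oxy]-13,14,15,16,20-pentanorlabda-5(10),8(17)-dien-19-oate
Product: 20 methyl 6β-hydroxy-12-[(tert-butyldimethylsilyl)oxy]-13,14,15,16,20-pentanorlabda-5(10),8(17)-dien-19-oate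
Conditions: (S)-Me-CBS oxazaborolidine (0.5 equiv), catecholborane (1.5 equiv), toluene, −78 °C; MeOH, then pH 7 buffer
Reagents that add atoms: none
Why: Corey–Bakshi–Shibata reduction: with the C5 alkenyl arm as the large group and C7H2 as the small one, the (S)-catalyst should deliver hydride to the α-face and give the 6R (6β) alcohol. Catecholborane avoids hydroboration of the methylene, and the neutral work-up avoids lactonisation onto C19.

Step 16
Reactants: 20 methyl 6β-hydroxy-12-[(tert-butyldimethylsilyl)oxy]-13,14,15,16,20-pentanorlabda-5(10),8(17)-dien-19-oate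
Product: 21 methyl 6β-hydroxy-12-[(tert-butyldimethylsilyl)oxy]-13,14,15,16-tetranor-5β,20-cyclolabd-8(17)-en-19-oate
Conditions: Et2Zn (3 equiv), CH2I2 (6 equiv), CH2Cl2, −20 → 0 °C; pyridine, then aq. NH4Cl
Reagents that add atoms: diiodomethane, ICI
Why: Et2Zn deprotonates the 6β-hydroxyl and exchange with CH2I2 puts an iodomethylzinc carbenoid on that oxygen; the carbenoid transfers CH2 to the C5=C10 alkene in a concerted butterfly transition state, forming C10–C20 and C5–C20 together. The closest known reaction type is the hydroxyl-directed Simmons–Smith (Furukawa) cyclopropanation of cyclic allylic alcohols, which is also used on ring-fusion tetrasubstituted alkenes as a route to angular methyl groups. The three-membered ring C5–C20–C10 closes by suprafacial [2+1] addition, the only mode open to a zinc carbenoid. Both new stereocentres, C5 and C10, are set by the C6 oxygen: the tether cannot reach the α-face, so C20 ends β even though the C4 ester and the C9 chain share that face. Two selectivities are needed. First, C5=C10 must react ahead of the C8 methylene; it is allylic to the zinc alkoxide and tetrasubstituted, hence closer and more nucleophilic, and the reagent is limited to about three equivalents at low temperature. Second, the zinc alkoxide must not acylate itself on the cis C19 ester; low temperature, a short reaction time and a non-basic quench are chosen for that reason.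

Step 17
Reactants: 21 methyl 6β-hydroxy-12-[(tert-butyldimethylsilyl)oxy]-13,14,15,16-tetranor-5β,20-cyclolabd-8(17)-en-19-oate
Product: 22 methyl 6-oxo-12-[(tert-butyldimethylsilyl)oxy]-13,14,15,16-tetranor-5β,20-cyclolabd-8(17)-en-19-oate
Conditions: Dess–Martin periodinane, NaHCO3, CH2Cl2, 0 °C → rt
Reagents that add atoms: none
Why: Buffered Dess–Martin oxidation of the cyclopropyl carbinol avoids the acid that would open it through a cyclopropylcarbinyl cation; once C6 is a ketone, lactonisation is no longer possible.

Step 18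
Reactants: 22 methyl 6-oxo-12-[(tert-butyldimethylsilyl)oxy]-13,14,15,16-tetranor-5β,20-cyclolabd-8(17)-en-19-oate
Product: 23 methyl 6-oxo-12-[(tert-butyldimethylsilyl)oxy]-13,14,15,16-tetranorlabd-8(17)-en-19-oate (5α-H, 10β-CH3)
Conditions: SmI2 (2.5 equiv), THF–DMPU, t-BuOH (2 equiv), −78 → 0 °C; pH 7 buffer
Reagents that add atoms: none
Why: Reductive cleavage of a cyclopropyl ketone: the ketyl opens the external C5–C20 bond, which overlaps with the carbonyl π-system, so C20 becomes the C10 methyl. The C5 enolate is protonated from the α-face, away from C20 and the C19 ester, to give the trans ring fusion; the ester is inert to SmI2 under these conditions.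

Step 19
Reactants: 23 methyl 6-oxo-12-[(tert-butyldimethylsilyl)oxy]-13,14,15,16-tetranorlabd-8(17)-en-19-oate
Product: 24 methyl 6α-hydroxy-12-[(tert-butyldimethylsilyl)oxy]-13,14,15,16-tetranorlabd-8(17)-en-19-oate
Conditions: SmI2 (2.5 equiv), H2O, Et3N, THF, 0 °C, short contact time
Reagents that add atoms: none
Why: Electron-transfer reduction of the ketone: the ketyl is protonated on carbon so that the C–O bond ends equatorial (α), which relieves the 1,3-diaxial contacts a 6β-oxygen would have with C20 and the C19 ester. The fast reaction outruns base-induced migration of the β,γ-alkene and reduction of the ester.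

Step 20
Reactants: 24 methyl 6α-hydroxy-12-[(tert-butyldimethylsilyl)oxy]-13,14,15,16-tetranorlabd-8(17)-en-19-oate
Product: 25 methyl 6α-acetoxy-12-[(tert-butyldimethylsilyl)oxy]-13,14,15,16-tetranorlabd-8(17)-en-19-oate
Conditions: Ac2O, DMAP, pyridine, rt
Reagents that add atoms: acetic anhydride, CC(=O)OC(C)=O
Why: DMAP-catalysed acylation of the equatorial secondary alcohol.

Step 21
Reactants: 25 methyl 6α-acetoxy-12-[(tert-butyldimethylsilyl)oxy]-13,14,15,16-tetranorlabd-8(17)-en-19-oate
Product: 26 methyl 6α-acetoxy-12-hydroxy-13,14,15,16-tetranorlabd-8(17)-en-19-oate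
Conditions: HF·pyridine, pyridine, THF, 0 °C → rt
Reagents that add atoms: none
Why: Buffered fluoride cleavage of the primary silyl ether leaves the acetate, the ester and the exocyclic alkene untouched.

Step 22
Reactants: 26 methyl 6α-acetoxy-12-hydroxy-13,14,15,16-tetranorlabd-8(17)-en-19-oate
Product: 27 methyl 6α-acetoxy-12-oxo-13,14,15,16-tetranorlabd-8(17)-en-19-oate
Conditions: Dess–Martin periodinane, NaHCO3, CH2Cl2, 0 °C
Reagents that add atoms: none
Why: Mild oxidation of the primary alcohol to the aldehyde, which is used directly.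

Step 23
Reactants: 27 methyl 6α-acetoxy-12-oxo-13,14,15,16-tetranorlabd-8(17)-en-19-oate
Product: 28 methyl (12Z)-6α-acetoxy-13-iodo-14,15-dinorlabda-8(17),12-dien-19-oate
Conditions: [Ph3PCH2CH3]I, n-BuLi, THF, 0 °C; I2, −78 °C; NaN(SiMe3)2, −78 → −20 °C; then 27, −78 → −20 °C
Reagents that add atoms: ethyltriphenylphosphonium iodide, CC[P+](c1ccccc1)(c1ccccc1)c1ccccc1.[I-]; iodine, II
Why: Stork–Zhao olefination: the α-iodoethylidene ylide adds to the aldehyde under kinetic control and should give the Z 2-iodoalkene (iodine cis to C11, C16 trans); acetate and ester survive the cold, brief exposure to the ylide.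

Step 24
Reactants: 28 methyl (12Z)-6α-acetoxy-13-iodo-14,15-dinorlabda-8(17),12-dien-19-oate
Product: 29 methyl (12Z)-6α-acetoxylabda-8(17),12,14-trien-19-oate (target)
Conditions: CH2=CHSnBu3, Pd(PPh3)4 (5 mol%), CuI, DMF, rt → 40 °C, dark
Reagents that add atoms: tributyl(vinyl)stannane, C=C[Sn](CCCC)(CCCC)CCCC
Why: Stille coupling proceeds with retention at the alkenyl iodide, so the vinyl group (C14, C15) ends cis to C11 and the 12Z diene results; the neutral, mild conditions spare the acetate, the methylene and the diene.

## Compound list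

1 | tert-butyl(but-3-yn-1-yloxy)dimethylsilane | C#CCCO[Si](C)(C)C(C)(C)C | starting material
2 | lithium 4-[(tert-butyldimethylsilyl)oxy]but-1-yn-1-ide | [Li]C#CCCO[Si](C)(C)C(C)(C)C | intermediate
3 | 5-[(tert-butyldimethylsilyl)oxy]pent-2-yn-1-ol | OCC#CCCO[Si](C)(C)C(C)(C)C | intermediate
4 | (2E)-5-[(tert-butyldimethylsilyl)oxy]pent-2-en-1-ol | OC/C=C/CCO[Si](C)(C)C(C)(C)C | intermediate
5 | (2E)-5-[(tert-butyldimethylsilyl)oxy]pent-2-en-1-yl methyl carbonate | COC(=O)OC/C=C/CCO[Si](C)(C)C(C)(C)C | intermediate
6 | methyl 2-oxocyclohexane-1-carboxylate | O=C1CCCCC1C(=O)OC | starting material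
7 | D-valine tert-butyl ester | CC(C)[C@@H](N)C(=O)OC(C)(C)C | starting material
8 | methyl 2-{[(2R)-1-tert-butoxy-3-methyl-1-oxobutan-2-yl]amino}cyclohex-1-ene-1-carboxylate | COC(=O)C1=C(N[C@H](C(C)C)C(=O)OC(C)(C)C)CCCC1 | intermediate
9 | methyl (1S)-2-{[(2R)-1-tert-butoxy-3-methyl-1-oxobutan-2-yl]imino}-1-methylcyclohexane-1-carboxylate | COC(=O)[C@@]1(C)CCCCC1=N[C@H](C(C)C)C(=O)OC(C)(C)C | intermediate
10 | methyl (1S)-1-methyl-2-oxocyclohexane-1-carboxylate | O=C1CCCC[C@]1(C)C(=O)OC | intermediate
11 | methyl (1S)-1-methyl-2-[(trimethylsilyl)oxy]cyclohex-2-ene-1-carboxylate | C[Si](C)(C)OC1=CCCC[C@]1(C)C(=O)OC | intermediate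
12 | methyl (1S)-3-{(3S)-5-[(tert-butyldimethylsilyl)oxy]pent-1-en-3-yl}-1-methyl-2-oxocyclohexane-1-carboxylate (C10 epimers) | C=C[C@H](CCO[Si](C)(C)C(C)(C)C)C1CCC[C@](C)(C(=O)OC)C1=O | intermediate
13 | methyl (1S)-3-{(3R)-5-[(tert-butyldimethylsilyl)oxy]-2-oxopentan-3-yl}-1-methyl-2-oxocyclohexane-1-carboxylate (C10 epimers) | CC(=O)[C@H](CCO[Si](C)(C)C(C)(C)C)C1CCC[C@](C)(C(=O)OC)C1=O | intermediate
14 | methyl (1S)-3-{(3R)-5-[(tert-butyldimethylsilyl)oxy]-2-methylpent-1-en-3-yl}-1-methyl-2-oxocyclohexane-1-carboxylate (C10 epimers) | C=C(C)[C@H](CCO[Si](C)(C)C(C)(C)C)C1CCC[C@](C)(C(=O)OC)C1=O | intermediate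
15 | methyl (1S)-3-{(3S)-5-[(tert-butyldimethylsilyl)oxy]-2-methylpent-1-en-3-yl}-1-methyl-2-{[(trifluoromethyl)sulfonyl]oxy}cyclohex-2-ene-1-carboxylate | C=C(C)[C@H](CCO[Si](C)(C)C(C)(C)C)C1=C(OS(=O)(=O)C(F)(F)F)[C@@](C)(C(=O)OC)CCC1 | intermediate
16 | methyl (1S)-2-(hydroxymethyl)-1-methyl-3-{(3S)-5-[(tert-butyldimethylsilyl)oxy]-2-methylpent-1-en-3-yl}cyclohex-2-ene-1-carboxylate | C=C(C)[C@H](CCO[Si](C)(C)C(C)(C)C)C1=C(CO)[C@@](C)(C(=O)OC)CCC1 | intermediate
17 | methyl (1S)-2-formyl-1-methyl-3-{(3S)-5-[(tert-butyldimethylsilyl)oxy]-2-methylpent-1-en-3-yl}cyclohex-2-ene-1-carboxylate | C=C(C)[C@H](CCO[Si](C)(C)C(C)(C)C)C1=C(C=O)[C@@](C)(C(=O)OC)CCC1 | intermediate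
18 | methyl 6ξ-hydroxy-12-[(tert-butyldimethylsilyl)oxy]-13,14,15,16,20-pentanorlabda-5(10),8(17)-dien-19-oate (4α-CH3, 4β-CO2Me, 9β chain; C6 epimers) | CC(C)(C)[Si](C)(C)OCC[C@H]1C(=C)CC(O)C2=C1CCC[C@]2(C)C(=O)OC | intermediate
19 | methyl 6-oxo-12-[(tert-butyldimethylsilyl)oxy]-13,14,15,16,20-pentanorlabda-5(10),8(17)-dien-19-oate | CC(C)(C)[Si](C)(C)OCC[C@H]1C(=C)CC(=O)C2=C1CCC[C@]2(C)C(=O)OC | intermediate
20 | methyl 6β-hydroxy-12-[(tert-butyldimethylsilyl)oxy]-13,14,15,16,20-pentanorlabda-5(10),8(17)-dien-19-oate | CC(C)(C)[Si](C)(C)OCC[C@H]1C(=C)C[C@@H](O)C2=C1CCC[C@]2(C)C(=O)OC | intermediate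
21 | methyl 6β-hydroxy-12-[(tert-butyldimethylsilyl)oxy]-13,14,15,16-tetranor-5β,20-cyclolabd-8(17)-en-19-oate (5β,10β-methano) | CC(C)(C)[Si](C)(C)OCC[C@H]1C(=C)C[C@@H](O)[C@]23C[C@@]13CCC[C@]2(C)C(=O)OC | intermediate
22 | methyl 6-oxo-12-[(tert-butyldimethylsilyl)oxy]-13,14,15,16-tetranor-5β,20-cyclolabd-8(17)-en-19-oate | CC(C)(C)[Si](C)(C)OCC[C@H]1C(=C)CC(=O)[C@]23C[C@@]13CCC[C@]2(C)C(=O)OC | intermediate
23 | methyl 6-oxo-12-[(tert-butyldimethylsilyl)oxy]-13,14,15,16-tetranorlabd-8(17)-en-19-oate (5α-H, 10β-CH3) | CC(C)(C)[Si](C)(C)OCC[C@H]1C(=C)CC(=O)[C@@H]2[C@]1(C)CCC[C@]2(C)C(=O)OC | intermediate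
24 | methyl 6α-hydroxy-12-[(tert-butyldimethylsilyl)oxy]-13,14,15,16-tetranorlabd-8(17)-en-19-oate | CC(C)(C)[Si](C)(C)OCC[C@H]1C(=C)C[C@H](O)[C@@H]2[C@]1(C)CCC[C@]2(C)C(=O)OC | intermediate
25 | methyl 6α-acetoxy-12-[(tert-butyldimethylsilyl)oxy]-13,14,15,16-tetranorlabd-8(17)-en-19-oate | CC(C)(C)[Si](C)(C)OCC[C@H]1C(=C)C[C@H](OC(C)=O)[C@@H]2[C@]1(C)CCC[C@]2(C)C(=O)OC | intermediate
26 | methyl 6α-acetoxy-12-hydroxy-13,14,15,16-tetranorlabd-8(17)-en-19-oate | OCC[C@H]1C(=C)C[C@H](OC(C)=O)[C@@H]2[C@]1(C)CCC[C@]2(C)C(=O)OC | intermediate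
27 | methyl 6α-acetoxy-12-oxo-13,14,15,16-tetranorlabd-8(17)-en-19-oate | O=CC[C@H]1C(=C)C[C@H](OC(C)=O)[C@@H]2[C@]1(C)CCC[C@]2(C)C(=O)OC | intermediate
28 | methyl (12Z)-6α-acetoxy-13-iodo-14,15-dinorlabda-8(17),12-dien-19-oate | C/C(I)=C/C[C@H]1C(=C)C[C@H](OC(C)=O)[C@@H]2[C@]1(C)CCC[C@]2(C)C(=O)OC | intermediate
29 | methyl (12Z)-6α-acetoxylabda-8(17),12,14-trien-19-oate, (4S,5R,6S,9S,10R) | C=C/C(C)=C\C[C@H]1C(=C)C[C@H](OC(C)=O)[C@@H]2[C@]1(C)CCC[C@]2(C)C(=O)OC | target

## Step count and least certain steps

Total: 24 steps. Longest linear sequence: 21 steps (6 → 29, steps 4–24); the three-step branch 1 → 5 joins in step 7.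

**Step 16 (key step).**
- What may go wrong: methylene transfer to the hindered tetrasubstituted alkene may be slow, because the C4 ester and the C9 chain crowd the β-face. The carbenoid may then be spent on the C8 methylene. The zinc alkoxide may also acylate itself on the neighbouring C19 ester (lactonisation), which removes the directing group.
- Fallback, from 20 back to 21: replace the alkoxide by a neutral coordinating ether.
  - Protect the hydroxyl under neutral conditions (2-(4-methoxybenzyloxy)-4-methylquinoline, MeOTf, MgO, PhCF3, rt) as the 6β-(4-methoxybenzyl) ether F1.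
  - Cyclopropanate under ether direction with preformed Zn(CH2I)2·DME in CH2Cl2 (0 °C → rt) to give the cyclopropane ether F2.
  - Release with DDQ in CH2Cl2–pH 7 buffer to return to 21.
  - No alkoxide is present at any point, so lactonisation cannot compete.

**Step 7.**
- What may go wrong: the fluoride-activated, α′-quaternary cyclic enolate may be too hindered to attack the substituted allyl terminus, leading to desilylation back to 10 or to the linear product.
- Fallback, from 10 back to 16: build C9 by auxiliary-controlled conjugate addition.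
  - Vilsmeier–Haack–Arnold reaction (PBr3, DMF, CHCl3, 0 → 60 °C) gives the β-bromo enal F3.
  - Horner–Wadsworth–Emmons reaction with diethyl {2-[(4R)-4-benzyl-2-oxo-1,3-oxazolidin-3-yl]-2-oxoethyl}phosphonate (LiCl, i-Pr2NEt, MeCN) gives the E dienoyl imide F4.
  - CH2=C(CH3)MgBr with CuBr·SMe2 (THF, −78 → −20 °C) adds 1,4 to the chelated s-cis imide, anti to the benzyl group, to give the adduct F5. The fully substituted δ-carbon should disfavour 1,6-addition.
  - LiBH4 (Et2O, 1 equiv H2O, 0 °C) removes the auxiliary to give the primary alcohol F6.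
  - TBSCl and imidazole give the silyl ether F7.
  - Coupling of the alkenyl bromide with Bu3SnCH2OH under the conditions of step 11 gives 16.

**Step 15 (with the enone made in step 14).**
- What may go wrong: the exocyclic alkene of 19 may migrate into ring B, followed by tautomerisation to a phenol, before the hindered ketone is reduced.
- Fallback, from the 6α-epimer of 18 back to 20: invert C6 without making the enone.
  - Mitsunobu reaction with chloroacetic acid (PPh3, DIAD, toluene, 0 °C) gives the 6β-chloroacetate F8.
  - Near-neutral cleavage with thiourea and NaHCO3 in EtOH gives 20.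

**Step 19.**
- What may go wrong: carbon protonation of the ketyl may show poor facial selectivity and give a mixture of C6 epimers. Any 6β-alkoxide would be lost as the 19,6β-lactone, so equilibration of the alcohol afterwards is not an option.
- Fallback, from 22 back to 24: classical metal–ammonia reduction of 22 itself (Li, NH3–THF, t-BuOH, −78 °C, NH4Cl quench). This opens the cyclopropane, passes through 23 without isolation, and reduces the ketone to the equatorial alcohol in one operation. The price is exposure of the hindered ester to the reductant for a short time.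

## Further compounds

F1 | step 16 | methyl 6β-[(4-methoxybenzyl)oxy]-12-[(tert-butyldimethylsilyl)oxy]-13,14,15,16,20-pentanorlabda-5(10),8(17)-dien-19-oate | CC(C)(C)[Si](C)(C)OCC[C@H]1C(=C)C[C@@H](OCc3ccc(OC)cc3)C2=C1CCC[C@]2(C)C(=O)OC
F2 | step 16 | methyl 6β-[(4-methoxybenzyl)oxy]-12-[(tert-butyldimethylsilyl)oxy]-13,14,15,16-tetranor-5β,20-cyclolabd-8(17)-en-19-oate | CC(C)(C)[Si](C)(C)OCC[C@H]1C(=C)C[C@@H](OCc4ccc(OC)cc4)[C@]23C[C@@]13CCC[C@]2(C)C(=O)OC
F3 | step 7 | methyl (1R)-2-bromo-3-formyl-1-methylcyclohex-2-ene-1-carboxylate | O=CC1=C(Br)[C@@](C)(C(=O)OC)CCC1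
F4 | step 7 | methyl (1R)-3-{(1E)-3-[(4R)-4-benzyl-2-oxo-1,3-oxazolidin-3-yl]-3-oxoprop-1-en-1-yl}-2-bromo-1-methylcyclohex-2-ene-1-carboxylate | O=C(/C=C/C1=C(Br)[C@@](C)(C(=O)OC)CCC1)N1[C@H](Cc2ccccc2)COC1=O
F5 | step 7 | methyl (1R)-3-{(3S)-1-[(4R)-4-benzyl-2-oxo-1,3-oxazolidin-3-yl]-4-methyl-1-oxopent-4-en-3-yl}-2-bromo-1-methylcyclohex-2-ene-1-carboxylate | O=C(C[C@@H](C(C)=C)C1=C(Br)[C@@](C)(C(=O)OC)CCC1)N1[C@H](Cc2ccccc2)COC1=O
F6 | step 7 | methyl (1R)-2-bromo-3-[(3S)-5-hydroxy-2-methylpent-1-en-3-yl]-1-methylcyclohex-2-ene-1-carboxylate | OCC[C@@H](C(C)=C)C1=C(Br)[C@@](C)(C(=O)OC)CCC1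
F7 | step 7 | methyl (1R)-2-bromo-3-{(3S)-5-[(tert-butyldimethylsilyl)oxy]-2-methylpent-1-en-3-yl}-1-methylcyclohex-2-ene-1-carboxylate | CC(C)(C)[Si](C)(C)OCC[C@@H](C(C)=C)C1=C(Br)[C@@](C)(C(=O)OC)CCC1
F8 | step 15 | methyl 6β-(chloroacetoxy)-12-[(tert-butyldimethylsilyl)oxy]-13,14,15,16,20-pentanorlabda-5(10),8(17)-dien-19-oate | CC(C)(C)[Si](C)(C)OCC[C@H]1C(=C)C[C@@H](OC(=O)CCl)C2=C1CCC[C@]2(C)C(=O)OC
F0 | step 19 | none | none
A1 | alternative 1 | methyl 8,8-(ethylenedioxy)-6-oxo-11,12,13,14,15,16,17-heptanorlabdan-19-oate (trans-fused) | O=C1CC2(OCCO2)C[C@@]3(C)CCC[C@](C)(C(=O)OC)[C@H]13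
A2 | alternative 1 | ring B bis(enol silane): 8,8-(ethylenedioxy)-6-(trimethylsilyloxy)cyclohex-5-ene carrying on C10 a methyl group and a 5-methoxy-4-methyl-5-(trimethylsilyloxy)pent-4-enyl chain | COC(O[Si](C)(C)C)=C(C)CCC[C@]1(C)CC2(OCCO2)CC(O[Si](C)(C)C)=C1
A3 | alternative 2 | methyl 3-oxo-6α-[(tert-butyldimethylsilyl)oxy]-12-(pivaloyloxy)-13,14,15,16-tetranorlabd-8(17)-en-19-oate | CC(C)(C)C(=O)OCC[C@H]1C(=C)C[C@H](O[Si](C)(C)C(C)(C)C)[C@@H]2[C@]1(C)CCC(=O)[C@]2(C)C(=O)OC
A4 | alternative 2 | methyl (6E,10E)-8-[(tert-butyldimethylsilyl)oxy]-2,6,10-trimethyl-3-oxo-13-(pivaloyloxy)trideca-6,10-dienoate | COC(=O)C(C)C(=O)CC/C(C)=C/[C@@H](O[Si](C)(C)C(C)(C)C)C/C(C)=C/CCOC(=O)C(C)(C)C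
A5 | alternative 3 | dimethyl 6α-[(tert-butyldimethylsilyl)oxy]-13,14,15,16-tetranorlabd-8(17)-ene-12,19-dioate | COC(=O)C[C@H]1C(=C)C[C@H](O[Si](C)(C)C(C)(C)C)[C@@H]2[C@]1(C)CCC[C@]2(C)C(=O)OC
A6 | alternative 3 | ring A radical precursor: methyl cyclohexanecarboxylate with 4α-CH3, a 5β-[3-bromo-1-(tert-butyldimethylsilyloxy)but-3-enyl] group and a 10α-[(E)-2-(methoxycarbonyl)vinyl]-10β-methyl unit | C=C(Br)C[C@H](O[Si](C)(C)C(C)(C)C)[C@@H]1[C@@](C)(/C=C/C(=O)OC)CCC[C@]1(C)C(=O)OC
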